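**Retrosynthetic overview**
- The only ring (the arene) is formed last, by a [4+2] benzannulation of an acyclic 2-alkynoic acid (supplies C1, C6, CO2H and the whole side chain) with a 1-methoxy-1,3-bis(silyloxy)penta-1,3-diene (supplies C2–C5, both OH groups and the ring CH3); loss of methanol aromatises.
- Key disconnection: the bond between ring carbon C6 (C3 of the alkynoic acid) and the first side-chain CH2. It is made from dilithium propiolate, an acetylenic homoenolate-type (d3) synthon, and 1-bromo-13-methyltetradecane. C3 is by nature the electrophilic β-carbon of the acid; here it is the nucleophile.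
- The bromide comes from Cu-catalysed coupling of isopentylmagnesium bromide with 1,10-dibromodecane; the diene comes from methyl 3-oxopentanoate.
- Convergent, no protecting-group or ester-hydrolysis step: 4 steps, longest linear sequence 3.

Assumption: the target has no stereocentre and no stereogenic double bond, so it is achiral and needs no stereocontrol; E/Z labels on the silyl enol ether intermediates are the expected major isomers and are erased on aromatisation.

**Step 1**
Reactants: 1 1,10-dibromodecane; 2 isopentylmagnesium bromide (3-methylbutylmagnesium bromide)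
Product: 3 1-bromo-13-methyltetradecane
Conditions: Li2CuCl4 (2 mol%), THF, −10 °C → rt; 1 used in 3-fold excess and recovered by distillation
Reagents that add atoms: none
Why: Kochi-type copper-catalysed sp3–sp3 cross-coupling of a primary Grignard reagent with a primary bromide, run with excess symmetrical dibromide so that mono-coupling dominates; no stereocentre is formed.

**Step 2**
Reactants: 3 1-bromo-13-methyltetradecane; 4 propiolic acid (prop-2-ynoic acid)
Product: 6 16-methylheptadec-2-ynoic acid, via dilithium propiolate 5 (not isolated)
Conditions: 4 (1.5 equiv), n-BuLi (3.0 equiv), THF–HMPA 4:1, −78 °C; then 3, NaI (10 mol%), −78 °C → rt, 16 h; aq. HCl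
Reagents that add atoms: none
Why: Alkylation of the propiolic acid dianion, an acetylenic homoenolate-type (d3, β-carboxyvinyl anion) synthon of reversed polarity, in which C3 (the electrophilic β-carbon of the alkynoic acid that results) acts as the nucleophile and displaces bromide from the electrophilic CH2Br carbon of 3 by SN2 in THF–HMPA, while the carboxylate shields the product from conjugate addition and delivers the acid oxidation level without a separate carboxylation or protection step; no stereocentre is formed.

**Step 3**
Reactants: 7 methyl 3-oxopentanoate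
Product: 9 (1Z,3Z)-1-methoxy-1,3-bis[(trimethylsilyl)oxy]penta-1,3-diene, via mono-silyl enol ether 8 (not isolated)
Conditions: TMSOTf (2.2 equiv), Et3N (2.4 equiv), Et2O, 0 °C → rt, 4 h; ammonium triflate layer removed, used crude
Reagents that add atoms: trimethylsilyl trifluoromethanesulfonate, C[Si](C)(C)OS(=O)(=O)C(F)(F)F
Why: One-pot double O-silylation of a β-keto ester with TMSOTf/Et3N (Simchen procedure for Chan-type 1,3-bis(silyloxy)dienes), in which the ketone is silylated first to the conjugated enol ether 8 and this is then enolised at the γ-CH2 onto the ester oxygen, giving the electron-rich diene whose C4 methyl becomes the ring methyl; no stereocentre is formed and the alkene geometry is lost on aromatisation.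

**Step 4**
Reactants: 6 16-methylheptadec-2-ynoic acid; 9 (1Z,3Z)-1-methoxy-1,3-bis[(trimethylsilyl)oxy]penta-1,3-diene
Product: 13 2,4-dihydroxy-5-methyl-6-(13-methyltetradecyl)benzoic acid, via silyl ynoate 10 (not isolated), via cycloadduct 11 (not isolated), via tris-silylated arene 12 (not isolated)
Conditions: HMDS (0.6 equiv), toluene, 80 °C, N2 sweep; then 9 (2 equiv), 130 °C, sealed tube, 24 h; then 1 M HCl, THF, rt, 1 h
Reagents that add atoms: none
Why: Diels–Alder benzannulation of a 2-alkynoate with a 1-alkoxy-1,3-bis(silyloxy)diene followed by aromatisation, in which the nucleophilic C4 terminus of 9 bonds to the β-carbon of silyl ynoate 10 and the ketene-acetal carbon to its α-carbon (placing CO2H between OH and the chain and CH3 next to the chain), 1,4-loss of methanol from 11 forms the only ring as an arene, and mild aqueous acid strips the three silyl groups so that no ester hydrolysis is needed; the two stereocentres of 11 are erased and the target is achiral.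

**Compound list**
1 | 1,10-dibromodecane | BrCCCCCCCCCCBr | starting material
2 | isopentylmagnesium bromide (3-methylbutylmagnesium bromide) | CC(C)CC[Mg]Br | starting material
3 | 1-bromo-13-methyltetradecane | CC(C)CCCCCCCCCCCCBr | intermediate
4 | propiolic acid (prop-2-ynoic acid) | C#CC(=O)O | starting material
5 | dilithium propiolate (dianion of 4, not isolated) | [Li+].[Li+].[C-]#CC(=O)[O-] | intermediate
6 | 16-methylheptadec-2-ynoic acid | CC(C)CCCCCCCCCCCCC#CC(=O)O | intermediate
7 | methyl 3-oxopentanoate | CCC(=O)CC(=O)OC | starting material
8 | methyl (2Z)-3-[(trimethylsilyl)oxy]pent-2-enoate (not isolated) | COC(=O)/C=C(/CC)O[Si](C)(C)C | intermediate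
9 | (1Z,3Z)-1-methoxy-1,3-bis[(trimethylsilyl)oxy]penta-1,3-diene | C/C=C(O[Si](C)(C)C)/C=C(/OC)O[Si](C)(C)C | intermediate
10 | trimethylsilyl 16-methylheptadec-2-ynoate (not isolated) | CC(C)CCCCCCCCCCCCC#CC(=O)O[Si](C)(C)C | intermediate
11 | trimethylsilyl 6-methoxy-3-methyl-2-(13-methyltetradecyl)-4,6-bis[(trimethylsilyl)oxy]cyclohexa-1,4-diene-1-carboxylate (not isolated; racemic, both stereocentres uncontrolled and destroyed on aromatisation) | C[Si](C)(C)OC(=O)C1=C(CCCCCCCCCCCCC(C)C)C(C)C(O[Si](C)(C)C)=CC1(OC)O[Si](C)(C)C | intermediate
12 | trimethylsilyl 5-methyl-6-(13-methyltetradecyl)-2,4-bis[(trimethylsilyl)oxy]benzoate (not isolated) | Cc1c(O[Si](C)(C)C)cc(O[Si](C)(C)C)c(C(=O)O[Si](C)(C)C)c1CCCCCCCCCCCCC(C)C | intermediate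
13 | 2,4-dihydroxy-5-methyl-6-(13-methyltetradecyl)benzoic acid | Cc1c(O)cc(O)c(C(=O)O)c1CCCCCCCCCCCCC(C)C | target

**Totals**
Total step count: 4. Longest linear sequence: 3 steps (Steps 1, 2, 4; the diene branch, Steps 3 and 4, is shorter).

**Three steps most likely to fail, with fallbacks**

Step 4 (highest risk). An internal, singly activated ynoate and a 4-methylated diene may cycloadd more slowly than the diene decomposes at 130 °C. The mixed ketal of 11 could also lose silanol instead of methanol and leave a 2-O-methyl ether. The fallback sets out from 6 and returns at 13, replacing the cycloaddition by an anionic Michael–Claisen annulation. 6 is esterified (Boc2O, DMAP, t-BuOH) to tert-butyl 16-methylheptadec-2-ynoate F1. The dianion of 7 (NaH, then n-BuLi, THF, 0 °C) adds through its γ-carbon to the β-carbon of F1, and the resulting ester-stabilised vinyl anion closes onto the methyl ester to give tert-butyl 2,4-dihydroxy-5-methyl-6-(13-methyltetradecyl)benzoate F2. TFA in CH2Cl2 at 0–20 °C then removes the tert-butyl group without basic hydrolysis and gives 13.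

Step 2. The propiolate dianion is a weak nucleophile; with a long primary bromide, alkylation may be incomplete or E2 may compete. The fallback sets out from 3 and returns at 6, using a masked, mono-anionic propiolate. 3 alkylates the lithium acetylide of commercial 3,3,3-triethoxyprop-1-yne (n-BuLi, THF/HMPA) to give 1,1,1-triethoxy-16-methylheptadec-2-yne F3. Dilute aqueous acid (TsOH, wet THF) opens the orthoester to ethyl 16-methylheptadec-2-ynoate F4. LiOH in aqueous THF followed by acidification gives 6.

Step 1. Mono-coupling of a symmetrical dibromide is statistical, and separating 3 from 1 and from the doubly coupled alkane may cost yield. The fallback sets out from 2 and returns at 3, using a partner with differentiated ends. 2 (2.2 equiv) is coupled under the same copper catalysis with commercial 10-bromodecan-1-ol to give 13-methyltetradecan-1-ol F5. Appel bromination (CBr4, PPh3, CH2Cl2) gives 3.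

**Further compounds**
F1 | step 4 | tert-butyl 16-methylheptadec-2-ynoate | CC(C)CCCCCCCCCCCCC#CC(=O)OC(C)(C)C
F2 | step 4 | tert-butyl 2,4-dihydroxy-5-methyl-6-(13-methyltetradecyl)benzoate | Cc1c(O)cc(O)c(C(=O)OC(C)(C)C)c1CCCCCCCCCCCCC(C)C
F3 | step 2 | 1,1,1-triethoxy-16-methylheptadec-2-yne | CCOC(OCC)(OCC)C#CCCCCCCCCCCCCC(C)C
F4 | step 2 | ethyl 16-methylheptadec-2-ynoate | CCOC(=O)C#CCCCCCCCCCCCCC(C)C
F5 | step 1 | 13-methyltetradecan-1-ol | CC(C)CCCCCCCCCCCCO
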